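The route rests on disconnecting the C4–C4a bond of pyran ring C. C4 is a diarylmethine carbon flanked by ring A (at C4a) and by ring D, whose ortho-methoxy and para-oxygen substituents make a C4 cation easy to form. In the key step, acid ionises the C4 carbinol of an acyclic precursor and ring A, already tethered through the C2–O1 aryl ether, closes ring C by Friedel–Crafts attack para to its benzyloxy group, setting C4 trans to the C3 aryl group in the same operation. The precursor carries C3 (from an auxiliary-controlled aldol), C3' (from asymmetric hydrogenation) and four benzyl ethers, removed at the end.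

Key step: step 17

Assumption: compound 1 is taken as a catalogue chemical, and in step 8 the ligand enantiomer that delivers the 3R product is fixed in a first run.

Step 1
Reactants: 1 2,4-dihydroxy-6-methoxybenzaldehyde
Product: 2 4-(benzyloxy)-2-hydroxy-6-methoxybenzaldehyde
Conditions: BnBr (1.05 equiv), KHCO3, MeCN, 60 °C
Reagents that add atoms: benzyl bromide, SMILES BrCc1ccccc1
Why: Williamson etherification; the 2-hydroxyl is held in a hydrogen bond to the formyl group, so the weak base should alkylate only the free, more acidic 4-hydroxyl para to the aldehyde.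

Step 2
Reactants: 2 4-(benzyloxy)-2-hydroxy-6-methoxybenzaldehyde
Product: 3 5-(benzyloxy)-2-formyl-3-methoxyphenyl trifluoromethanesulfonate
Conditions: Tf2O, pyridine, CH2Cl2, 0 °C
Reagents that add atoms: trifluoromethanesulfonic anhydride, SMILES O=S(=O)(OS(=O)(=O)C(F)(F)F)C(F)(F)F
Why: O-sulfonylation of the remaining phenol gives the aryl triflate that serves as the cross-coupling handle for the ring D–C3' bond.

Step 3
Reactants: 4 7-hydroxychroman-4-one
Product: 5 7-(benzyloxy)chroman-4-one
Conditions: BnBr, K2CO3, DMF, 60 °C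
Reagents that add atoms: benzyl bromide, SMILES BrCc1ccccc1
Why: Williamson etherification of the only phenol.

Step 4
Reactants: 5 7-(benzyloxy)chroman-4-one
Product: 6 rac-7-(benzyloxy)-3-bromochroman-4-one
Conditions: CuBr2 (2.1 equiv), EtOAc/CHCl3, reflux
Reagents that add atoms: copper dibromide (CuBr2), SMILES [Cu+2].[Br-].[Br-]
Why: α-Bromination of the ketone through its enol with CuBr2, the standard route to 3-bromochroman-4-ones; the carbonyl-deactivated arene should not be brominated.

Step 5
Reactants: 6 rac-7-(benzyloxy)-3-bromochroman-4-one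
Product: 7 7-(benzyloxy)-3-bromochroman-4-ol (racemic cis/trans mixture)
Conditions: NaBH4, MeOH/THF, 0 °C
Reagents that add atoms: none
Why: Hydride reduction of the α-bromo ketone to the bromohydrin; its configuration is irrelevant because both carbons become sp2 in the next step.

Step 6
Reactants: 7 7-(benzyloxy)-3-bromochroman-4-ol
Product: 8 7-(benzyloxy)-3-bromo-2H-chromene
Conditions: TsOH·H2O (5 mol %), toluene, reflux (Dean–Stark)
Reagents that add atoms: none
Why: Acid-catalysed E1 dehydration through the C4 benzylic cation, stabilised by the para 7-benzyloxy group; loss of H3 gives the conjugated alkenyl bromide.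

Step 7
Reactants: 3 5-(benzyloxy)-2-formyl-3-methoxyphenyl trifluoromethanesulfonate; 8 7-(benzyloxy)-3-bromo-2H-chromene
Product: 10 4-(benzyloxy)-2-[7-(benzyloxy)-2H-chromen-3-yl]-6-methoxybenzaldehyde, via aryl pinacol boronate 9 (not isolated)
Conditions: B2pin2, PdCl2(dppf) (5 mol %), KOAc, dioxane, 80 °C; then 8, aq K3PO4, 80 °C
Reagents that add atoms: none
Why: One-pot Miyaura borylation of the aryl triflate followed by Suzuki–Miyaura coupling with the cyclic alkenyl bromide, both routine for ortho-formyl aryl triflates, forms the ring D–C3' bond.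

Step 8
Reactants: 10 4-(benzyloxy)-2-[7-(benzyloxy)-2H-chromen-3-yl]-6-methoxybenzaldehyde
Product: 11 4-(benzyloxy)-2-[(3R)-7-(benzyloxy)chroman-3-yl]-6-methoxybenzaldehyde
Conditions: [Ir(cod)(L)]BArF (1 mol %; L = ThrePHOX phosphinite–oxazoline of the appropriate hand, BArF = B[3,5-(CF3)2C6H3]4), H2 (50 bar), CH2Cl2, rt
Reagents that add atoms: none
Why: Iridium-catalysed asymmetric hydrogenation of a 3-aryl-2H-chromene, the established entry to enantioenriched isoflavans, should set C3' as R by catalyst-controlled delivery of H2 to one alkene face, while the benzyl ethers are inert to the homogeneous catalyst and the hindered, electron-rich formyl group is expected to stay a spectator under base-free conditions.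

Step 9
Reactants: 12 2,6-dimethoxyphenol
Product: 13 2-(benzyloxy)-1,3-dimethoxybenzene
Conditions: BnBr, K2CO3, DMF, 60 °C
Reagents that add atoms: benzyl bromide, SMILES BrCc1ccccc1
Why: Williamson etherification, which also removes the para-directing free phenol before the bromination.

Step 10
Reactants: 13 2-(benzyloxy)-1,3-dimethoxybenzene
Product: 14 3-(benzyloxy)-1-bromo-2,4-dimethoxybenzene
Conditions: NBS (1.0 equiv), MeCN, 0 °C to rt
Reagents that add atoms: N-bromosuccinimide, SMILES O=C1CCC(=O)N1Br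
Why: Electrophilic aromatic bromination at the carbon ortho to one methoxy group and para to the other, the most activated site because the flanked central benzyloxy group is twisted out of conjugation (the pattern known for 1,2,3-trialkoxybenzenes).

Step 11
Reactants: 14 3-(benzyloxy)-1-bromo-2,4-dimethoxybenzene
Product: 15 diethyl 2-[3-(benzyloxy)-2,4-dimethoxyphenyl]malonate
Conditions: diethyl malonate, Pd2(dba)3 (1 mol %), P(tBu)3·HBF4 (4 mol %), K3PO4, toluene, 80 °C
Reagents that add atoms: diethyl malonate, SMILES CCOC(=O)CC(=O)OCC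
Why: Palladium-catalysed α-arylation of a malonate enolate, for which the bulky trialkylphosphine is the standard ligand with electron-rich, ortho-substituted aryl bromides.

Step 12
Reactants: 15 diethyl 2-[3-(benzyloxy)-2,4-dimethoxyphenyl]malonate
Product: 17 2-[3-(benzyloxy)-2,4-dimethoxyphenyl]acetic acid, via arylmalonic acid 16 (not isolated)
Conditions: NaOH, EtOH/H2O, 80 °C; then HCl (pH 1), 70 °C
Reagents that add atoms: sodium hydroxide, SMILES [Na+].[OH-]
Why: Saponification followed by thermal decarboxylation of the arylmalonic acid (the end-game of a malonic ester synthesis), under which aryl benzyl ethers are stable.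

Step 13
Reactants: 17 2-[3-(benzyloxy)-2,4-dimethoxyphenyl]acetic acid; 18 (S)-4-benzyloxazolidin-2-one
Product: 20 (4S)-4-benzyl-3-{2-[3-(benzyloxy)-2,4-dimethoxyphenyl]acetyl}oxazolidin-2-one, via mixed pivalic anhydride 19 (not isolated)
Conditions: PivCl, Et3N, THF, −20 °C; then 18, LiCl, rt
Reagents that add atoms: none
Why: N-acylation of the auxiliary through the mixed anhydride under the LiCl/Et3N protocol, which avoids strong base on the acidic arylacetyl unit.

Step 14
Reactants: 20 (4S)-4-benzyl-3-{2-[3-(benzyloxy)-2,4-dimethoxyphenyl]acetyl}oxazolidin-2-one; 11 4-(benzyloxy)-2-[(3R)-7-(benzyloxy)chroman-3-yl]-6-methoxybenzaldehyde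
Product: 22 (4S)-4-benzyl-3-[(2S,3S)-3-{4-(benzyloxy)-2-[(3R)-7-(benzyloxy)chroman-3-yl]-6-methoxyphenyl}-2-[3-(benzyloxy)-2,4-dimethoxyphenyl]-3-hydroxypropanoyl]oxazolidin-2-one, via dibutylboron Z-enolate 21 (not isolated)
Conditions: Bu2BOTf, Et3N, CH2Cl2, −78 to 0 °C; then 11, −78 to 0 °C; pH 7 buffer, MeOH, H2O2
Reagents that add atoms: none
Why: Evans syn-aldol addition in which the boron Z-enolate reacts through a Zimmerman–Traxler chair on the face away from the auxiliary benzyl group, setting the α-carbon (the future C3) as S and the carbinol as a single (S) epimer, of which only the former has to survive.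

Step 15
Reactants: 22 the syn-aldol adduct
Product: 23 (1S,2R)-1-{4-(benzyloxy)-2-[(3R)-7-(benzyloxy)chroman-3-yl]-6-methoxyphenyl}-2-[3-(benzyloxy)-2,4-dimethoxyphenyl]propane-1,3-diol
Conditions: LiBH4, MeOH (1 equiv), THF, 0 °C
Reagents that add atoms: none
Why: Reductive cleavage of the N-acyl oxazolidinone to the primary alcohol with release of the auxiliary; the fast reduction at 0 °C should leave the α-aryl centre untouched (its descriptor changes to R only through the priority rules).

Step 16
Reactants: 23 the 1,3-diol; 24 3-(benzyloxy)phenol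
Product: 25 (1S,2R)-1-{4-(benzyloxy)-2-[(3R)-7-(benzyloxy)chroman-3-yl]-6-methoxyphenyl}-2-[3-(benzyloxy)-2,4-dimethoxyphenyl]-3-[3-(benzyloxy)phenoxy]propan-1-ol
Conditions: PPh3, DIAD, THF, 0 °C to rt
Reagents that add atoms: none
Why: Mitsunobu etherification of the primary alcohol by the phenol; the secondary benzylic hydroxyl, buried beside the doubly ortho-substituted ring D, should not compete, and no stereocentre is involved.

Step 17
Reactants: 25 the acyclic carbinol
Product: 26 (3R,4S)-7-(benzyloxy)-4-{4-(benzyloxy)-2-[(3R)-7-(benzyloxy)chroman-3-yl]-6-methoxyphenyl}-3-[3-(benzyloxy)-2,4-dimethoxyphenyl]chroman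
Conditions: Bi(OTf)3 (10 mol %), CH2Cl2 (0.01 M), −20 to 0 °C
Reagents that add atoms: none
Why: Bi(OTf)3 (and the triflic acid it releases) ionises the benzylic C4–OH to a cation delocalised into ring D through its ortho-methoxy and para-benzyloxy groups, and the tethered ring A attacks it in an electrophilic aromatic substitution that forms C4–C4a; the closest known reaction type is the acid-mediated intramolecular Friedel–Crafts alkylation of 1-aryl-3-aryloxypropan-1-ols to 4-arylchromans. Ring C closes as a six-membered ring, exo with respect to the departing C4–O bond (6-exo-tet in the ionised limit) and endo with respect to the attacking arene bond C8a=C4a, both carbons of which end up in the ring. The new C4 centre is controlled by the existing C3 centre (1,2-induction): in the chair-like transition state the C3 aryl group and ring D both sit pseudo-equatorial, which should give the trans (3R,4S) isomer, also the more stable one. Because the cation is planar, the (1S) configuration of the carbinol is erased and only C3 from the aldol matters. The step needs regioselectivity on ring A, secured by attack at the carbon para to the benzyloxy group and ortho to O1 instead of the crowded carbon between the two oxygens, and it needs the cation to be trapped before it loses H3, secured by high dilution, low temperature and the proximity of the nucleophile.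

Step 18
Reactants: 26 the tetra-O-benzyl ether
Product: 27 (3R,4S)-4-{4-hydroxy-2-[(3R)-7-hydroxychroman-3-yl]-6-methoxyphenyl}-3-(3-hydroxy-2,4-dimethoxyphenyl)chroman-7-ol (CNP0305801.1)
Conditions: H2 (1 atm), 10% Pd/C, EtOAc/MeOH, rt
Reagents that add atoms: none
Why: Hydrogenolysis of the four aryl benzyl ethers; the chroman C–O bonds are not benzylic and the skeleton carries no other reducible group, so the three stereocentres are untouched.

Compound list
1 | 2,4-dihydroxy-6-methoxybenzaldehyde | COc1cc(O)cc(O)c1C=O | starting material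
2 | 4-(benzyloxy)-2-hydroxy-6-methoxybenzaldehyde | COc1cc(OCc2ccccc2)cc(O)c1C=O | intermediate
3 | 5-(benzyloxy)-2-formyl-3-methoxyphenyl trifluoromethanesulfonate | COc1cc(OCc2ccccc2)cc(OS(=O)(=O)C(F)(F)F)c1C=O | intermediate
4 | 7-hydroxychroman-4-one | O=C1CCOc2cc(O)ccc12 | starting material
5 | 7-(benzyloxy)chroman-4-one | O=C1CCOc2cc(OCc3ccccc3)ccc12 | intermediate
6 | rac-7-(benzyloxy)-3-bromochroman-4-one | O=C1C(Br)COc2cc(OCc3ccccc3)ccc12 | intermediate
7 | 7-(benzyloxy)-3-bromochroman-4-ol (racemic cis/trans mixture) | OC1C(Br)COc2cc(OCc3ccccc3)ccc12 | intermediate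
8 | 7-(benzyloxy)-3-bromo-2H-chromene | BrC1=Cc2ccc(OCc3ccccc3)cc2OC1 | intermediate
9 | 4-(benzyloxy)-2-methoxy-6-(4,4,5,5-tetramethyl-1,3,2-dioxaborolan-2-yl)benzaldehyde (not isolated) | COc1cc(OCc2ccccc2)cc(B2OC(C)(C)C(C)(C)O2)c1C=O | intermediate
10 | 4-(benzyloxy)-2-[7-(benzyloxy)-2H-chromen-3-yl]-6-methoxybenzaldehyde | COc1cc(OCc2ccccc2)cc(C2=Cc3ccc(OCc4ccccc4)cc3OC2)c1C=O | intermediate
11 | 4-(benzyloxy)-2-[(3R)-7-(benzyloxy)chroman-3-yl]-6-methoxybenzaldehyde | COc1cc(OCc2ccccc2)cc([C@@H]2COc3cc(OCc4ccccc4)ccc3C2)c1C=O | intermediate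
12 | 2,6-dimethoxyphenol | COc1cccc(OC)c1O | starting material
13 | 2-(benzyloxy)-1,3-dimethoxybenzene | COc1cccc(OC)c1OCc1ccccc1 | intermediate
14 | 3-(benzyloxy)-1-bromo-2,4-dimethoxybenzene | COc1ccc(Br)c(OC)c1OCc1ccccc1 | intermediate
15 | diethyl 2-[3-(benzyloxy)-2,4-dimethoxyphenyl]malonate | CCOC(=O)C(C(=O)OCC)c1ccc(OC)c(OCc2ccccc2)c1OC | intermediate
16 | 2-[3-(benzyloxy)-2,4-dimethoxyphenyl]malonic acid (not isolated) | OC(=O)C(C(=O)O)c1ccc(OC)c(OCc2ccccc2)c1OC | intermediate
17 | 2-[3-(benzyloxy)-2,4-dimethoxyphenyl]acetic acid | OC(=O)Cc1ccc(OC)c(OCc2ccccc2)c1OC | intermediate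
18 | (S)-4-benzyloxazolidin-2-one | O=C1OC[C@H](Cc2ccccc2)N1 | starting material
19 | 2-[3-(benzyloxy)-2,4-dimethoxyphenyl]acetic pivalic anhydride (not isolated) | CC(C)(C)C(=O)OC(=O)Cc1ccc(OC)c(OCc2ccccc2)c1OC | intermediate
20 | (4S)-4-benzyl-3-{2-[3-(benzyloxy)-2,4-dimethoxyphenyl]acetyl}oxazolidin-2-one | COc1ccc(CC(=O)N2[C@@H](Cc3ccccc3)COC2=O)c(OC)c1OCc1ccccc1 | intermediate
21 | dibutylboron Z-enolate of 20 (not isolated) | CCCCB(CCCC)O/C(=C\c1ccc(OC)c(OCc2ccccc2)c1OC)N1[C@@H](Cc2ccccc2)COC1=O | intermediate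
22 | (4S)-4-benzyl-3-[(2S,3S)-3-{4-(benzyloxy)-2-[(3R)-7-(benzyloxy)chroman-3-yl]-6-methoxyphenyl}-2-[3-(benzyloxy)-2,4-dimethoxyphenyl]-3-hydroxypropanoyl]oxazolidin-2-one | COc1ccc([C@H](C(=O)N2[C@@H](Cc3ccccc3)COC2=O)[C@H](O)c2c(OC)cc(OCc3ccccc3)cc2[C@@H]2COc3cc(OCc4ccccc4)ccc3C2)c(OC)c1OCc1ccccc1 | intermediate
23 | (1S,2R)-1-{4-(benzyloxy)-2-[(3R)-7-(benzyloxy)chroman-3-yl]-6-methoxyphenyl}-2-[3-(benzyloxy)-2,4-dimethoxyphenyl]propane-1,3-diol | COc1ccc([C@H](CO)[C@H](O)c2c(OC)cc(OCc3ccccc3)cc2[C@@H]2COc3cc(OCc4ccccc4)ccc3C2)c(OC)c1OCc1ccccc1 | intermediate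
24 | 3-(benzyloxy)phenol | Oc1cccc(OCc2ccccc2)c1 | starting material
25 | (1S,2R)-1-{4-(benzyloxy)-2-[(3R)-7-(benzyloxy)chroman-3-yl]-6-methoxyphenyl}-2-[3-(benzyloxy)-2,4-dimethoxyphenyl]-3-[3-(benzyloxy)phenoxy]propan-1-ol | COc1ccc([C@H](COc2cccc(OCc3ccccc3)c2)[C@H](O)c2c(OC)cc(OCc3ccccc3)cc2[C@@H]2COc3cc(OCc4ccccc4)ccc3C2)c(OC)c1OCc1ccccc1 | intermediate
26 | (3R,4S)-7-(benzyloxy)-4-{4-(benzyloxy)-2-[(3R)-7-(benzyloxy)chroman-3-yl]-6-methoxyphenyl}-3-[3-(benzyloxy)-2,4-dimethoxyphenyl]chroman | COc1ccc([C@@H]2COc3cc(OCc4ccccc4)ccc3[C@H]2c2c(OC)cc(OCc4ccccc4)cc2[C@@H]2COc3cc(OCc4ccccc4)ccc3C2)c(OC)c1OCc1ccccc1 | intermediate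
27 | (3R,4S)-4-{4-hydroxy-2-[(3R)-7-hydroxychroman-3-yl]-6-methoxyphenyl}-3-(3-hydroxy-2,4-dimethoxyphenyl)chroman-7-ol | COc1ccc([C@@H]2COc3cc(O)ccc3[C@H]2c2c(OC)cc(O)cc2[C@@H]2COc3cc(O)ccc3C2)c(OC)c1O | target

Total step count: 18. Longest linear sequence: 11 steps (steps 3–8, then 14–18).

Steps most likely to fail

1. Step 17. The planar C4 cation may be captured from both faces (incomplete 1,2-induction), so that the cis C4 epimer forms beside 26. The fallback moves stereocontrol from the kinetic ring closure to a separate thermodynamic equilibration. Setting out from 25, the closure is run as in step 17 and the cis epimer, (3R,4R)-7-(benzyloxy)-4-{4-(benzyloxy)-2-[(3R)-7-(benzyloxy)chroman-3-yl]-6-methoxyphenyl}-3-[3-(benzyloxy)-2,4-dimethoxyphenyl]chroman F1, is kept with the mixture. Treatment with KOtBu in DMSO (rt to 50 °C) reversibly deprotonates the doubly benzylic C4–H, which is the known base-mediated cis-to-trans isomerisation of 3,4-diarylchromans. C3, whose hydrogen is only singly benzylic, should be left alone, and the material converges on the trans isomer, returning to the route at 26.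

2. Step 14. Addition of the boron enolate to the doubly ortho-substituted, electron-rich aldehyde may be too slow, and the adduct may revert by retro-aldol cleavage. The fallback changes the auxiliary and the enolate metal so that the aldehyde is activated by a Lewis acid. Setting out from acid 17, coupling with (S)-4-benzylthiazolidine-2-thione (EDC·HCl, DMAP, CH2Cl2) gives (4S)-4-benzyl-3-{2-[3-(benzyloxy)-2,4-dimethoxyphenyl]acetyl}thiazolidine-2-thione F2. Its chlorotitanium enolate (TiCl4, iPr2NEt, N-methyl-2-pyrrolidinone, CH2Cl2, −78 to 0 °C) adds to 11 to give the syn adduct (4S)-4-benzyl-3-[(2S,3S)-3-{4-(benzyloxy)-2-[(3R)-7-(benzyloxy)chroman-3-yl]-6-methoxyphenyl}-2-[3-(benzyloxy)-2,4-dimethoxyphenyl]-3-hydroxypropanoyl]thiazolidine-2-thione F3, with the same configuration at the α-carbon. LiBH4 in THF cleaves the thione auxiliary directly, and the route is rejoined at diol 23.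

3. Step 8. Facial discrimination of the ortho-substituted 3-aryl-2H-chromene by the chiral catalyst may be incomplete, leaving 11 of insufficient enantiopurity. The fallback secures C3' by separation of diastereomers instead of catalyst control. Setting out from 10, hydrogenation with the achiral catalyst [Ir(cod)(PCy3)(py)]PF6 (H2, CH2Cl2) gives racemic 4-(benzyloxy)-2-[7-(benzyloxy)chroman-3-yl]-6-methoxybenzaldehyde F4. The aldol of step 14 then gives 22 together with its C3' epimer, (4S)-4-benzyl-3-[(2S,3S)-3-{4-(benzyloxy)-2-[(3S)-7-(benzyloxy)chroman-3-yl]-6-methoxyphenyl}-2-[3-(benzyloxy)-2,4-dimethoxyphenyl]-3-hydroxypropanoyl]oxazolidin-2-one F5. The two are diastereomers and are separated by chromatography, and the route is rejoined at 22.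

Further compounds
F1 | step 17 | (3R,4R)-7-(benzyloxy)-4-{4-(benzyloxy)-2-[(3R)-7-(benzyloxy)chroman-3-yl]-6-methoxyphenyl}-3-[3-(benzyloxy)-2,4-dimethoxyphenyl]chroman | COc1ccc([C@@H]2COc3cc(OCc4ccccc4)ccc3[C@@H]2c2c(OC)cc(OCc4ccccc4)cc2[C@@H]2COc3cc(OCc4ccccc4)ccc3C2)c(OC)c1OCc1ccccc1
F2 | step 14 | (4S)-4-benzyl-3-{2-[3-(benzyloxy)-2,4-dimethoxyphenyl]acetyl}thiazolidine-2-thione | COc1ccc(CC(=O)N2[C@@H](Cc3ccccc3)CSC2=S)c(OC)c1OCc1ccccc1
F3 | step 14 | (4S)-4-benzyl-3-[(2S,3S)-3-{4-(benzyloxy)-2-[(3R)-7-(benzyloxy)chroman-3-yl]-6-methoxyphenyl}-2-[3-(benzyloxy)-2,4-dimethoxyphenyl]-3-hydroxypropanoyl]thiazolidine-2-thione | COc1ccc([C@H](C(=O)N2[C@@H](Cc3ccccc3)CSC2=S)[C@H](O)c2c(OC)cc(OCc3ccccc3)cc2[C@@H]2COc3cc(OCc4ccccc4)ccc3C2)c(OC)c1OCc1ccccc1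
F4 | step 8 | rac-4-(benzyloxy)-2-[7-(benzyloxy)chroman-3-yl]-6-methoxybenzaldehyde | COc1cc(OCc2ccccc2)cc(C2COc3cc(OCc4ccccc4)ccc3C2)c1C=O
F5 | step 8 | (4S)-4-benzyl-3-[(2S,3S)-3-{4-(benzyloxy)-2-[(3S)-7-(benzyloxy)chroman-3-yl]-6-methoxyphenyl}-2-[3-(benzyloxy)-2,4-dimethoxyphenyl]-3-hydroxypropanoyl]oxazolidin-2-one | COc1ccc([C@H](C(=O)N2[C@@H](Cc3ccccc3)COC2=O)[C@H](O)c2c(OC)cc(OCc3ccccc3)cc2[C@H]2COc3cc(OCc4ccccc4)ccc3C2)c(OC)c1OCc1ccccc1
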